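**Strategy.** The target is cut at the central ring, where the butanoyl-bearing carbon C1 and the adjacent hydroxyl-bearing carbon C2 of the fully substituted phloroglucinol nucleus are made together. An aryne spanning C1–C2 inserts into the C–O bond of butyric acid, so the aryl–oxygen bond at C2 and the aryl–carbonyl bond at C1 form in one operation, using the ortho acyl/hydroxyl pair of that ring. The aryne precursor is a hexasubstituted 2-(trimethylsilyl)aryl triflate carrying two benzyloxy groups and two di-O-benzyl aspidinol arms on methylene bridges. It is assembled by twofold Friedel–Crafts benzylation of a pre-differentiated bromophenol, then retro-Brook silyl migration and triflation. Hydrogenolysis finishes the synthesis.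

Key step: step 10

**Remarks on the chemistry (assumptions).**
- Central-ring numbering used below: C1 carries silicon (later butanoyl), C2 the triflate (later hydroxyl), C3 and C5 the arms, C4 and C6 the benzyloxy groups.
- One particular hydroxyl cannot be left free selectively among seven phenols. The lone free central hydroxyl is therefore carried from commercial 3,5-bis(benzyloxy)phenol 8, and the arms are introduced already benzylated.
- Butyllithium would otherwise meet two enolisable ketones. Both outer butanoyl groups are therefore masked as trimethylsilyl enol ethers for the lithiation step only. They are drawn as (Z) isomers; the geometry is of no consequence because they are hydrolysed in the same step.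

Step 1
Reactants: 1 2-methylphloroglucinol; 2 butyryl chloride
Product: 3 1-(2,4,6-trihydroxy-3-methylphenyl)butan-1-one
Conditions: AlCl3 (3.5 equiv), PhNO2, rt → 60 °C; aq. HCl work-up
Reagents that add atoms: none
Why: Friedel–Crafts C-acylation of a highly activated triol whose two free ring positions are equivalent, so one equivalent of acid chloride should give a single monoketone.

Step 2
Reactants: 3 1-(2,4,6-trihydroxy-3-methylphenyl)butan-1-one
Product: 4 aspidinol, 1-(2,6-dihydroxy-4-methoxy-3-methylphenyl)butan-1-one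
Conditions: Me2SO4 (1.0 equiv), K2CO3 (1.1 equiv), acetone, rt
Reagents that add atoms: dimethyl sulfate, COS(=O)(=O)OC
Why: Williamson O-methylation in which the 4-hydroxyl, para to the ketone and the only one not hydrogen-bonded to the carbonyl, is the most acidic and should react selectively with one equivalent of reagent.

Step 3
Reactants: 4 aspidinol
Product: 5 3-butanoyl-2,4-dihydroxy-6-methoxy-5-methylbenzaldehyde
Conditions: POCl3 (1.5 equiv), DMF (3 equiv), MeCN, 0 °C → rt; then H2O, 50 °C
Reagents that add atoms: N,N-dimethylformamide, CN(C)C=O (formyl carbon); water, O (formyl oxygen)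
Why: Vilsmeier–Haack formylation at the only unsubstituted ring carbon, which is activated by three oxygen substituents and reacts well below the temperature at which the ketone side chain would be attacked.

Step 4
Reactants: 5 3-butanoyl-2,4-dihydroxy-6-methoxy-5-methylbenzaldehyde
Product: 6 2,4-bis(benzyloxy)-3-butanoyl-6-methoxy-5-methylbenzaldehyde
Conditions: BnBr (2.6 equiv), K2CO3 (3 equiv), DMF, 60 °C
Reagents that add atoms: benzyl bromide, BrCc1ccccc1
Why: Williamson O-benzylation of both chelated phenols in a polar aprotic solvent, where O-alkylation is favoured over dearomatising C-alkylation of the fully substituted ring.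

Step 5
Reactants: 6 2,4-bis(benzyloxy)-3-butanoyl-6-methoxy-5-methylbenzaldehyde
Product: 7 1-[2,6-bis(benzyloxy)-3-(hydroxymethyl)-4-methoxy-5-methylphenyl]butan-1-one
Conditions: NaBH4 (0.6 equiv), THF/MeOH, −40 → −20 °C
Reagents that add atoms: none
Why: Chemoselective borohydride reduction, since the aldehyde is reduced much faster at low temperature than the aryl ketone flanked by two ortho benzyloxy groups.

Step 6
Reactants: 8 3,5-bis(benzyloxy)phenol
Product: 9 3,5-bis(benzyloxy)-2-bromophenol
Conditions: NBS (1.0 equiv), CH2Cl2, −78 → 0 °C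
Reagents that add atoms: N-bromosuccinimide, O=C1CCC(=O)N1Br
Why: Electrophilic aromatic bromination that, at low temperature in a non-polar solvent, should be delivered ortho to the free hydroxyl by hydrogen bonding, any 4-bromo isomer being removed by chromatography.

Step 7
Reactants: 9 3,5-bis(benzyloxy)-2-bromophenol; 7 1-[2,6-bis(benzyloxy)-3-(hydroxymethyl)-4-methoxy-5-methylphenyl]butan-1-one (2.2 equiv)
Product: 10 3,5-bis(benzyloxy)-4,6-bis{[2,4-bis(benzyloxy)-3-butanoyl-6-methoxy-5-methylphenyl]methyl}-2-bromophenol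
Conditions: Sc(OTf)3 (5 mol %), CH2Cl2/MeNO2, 0 °C → rt
Reagents that add atoms: none
Why: Twofold Friedel–Crafts benzylation in which catalytic Sc(OTf)3 ionises the 2,4,6-trioxygenated benzylic alcohol to a stabilised cation that is captured at C4 and C6 of 9, the only unsubstituted ring carbons, while bromine blocks C2 and any O-benzylation of the free phenol reverts under the acid catalysis.

Step 8
Reactants: 10 3,5-bis(benzyloxy)-4,6-bis{[2,4-bis(benzyloxy)-3-butanoyl-6-methoxy-5-methylphenyl]methyl}-2-bromophenol
Product: 11 tris-silyl derivative of 10 (aryl trimethylsilyl ether; both butanoyl groups as (Z)-1-(trimethylsilyloxy)but-1-enyl groups)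
Conditions: TMSOTf (4 equiv), Et3N (6 equiv), CH2Cl2, 0 °C → rt; non-aqueous work-up (pentane, filtration), used crude
Reagents that add atoms: trimethylsilyl trifluoromethanesulfonate, C[Si](C)(C)OS(=O)(=O)C(F)(F)F
Why: Silylation with soft enolisation, which places the migrating silyl group on the central phenol and at the same time masks both ketones and their acidic alpha-hydrogens as silyl enol ethers against the organolithium of step 9.

Step 9
Reactants: 11 tris-silyl derivative of 10
Product: 15 3,5-bis(benzyloxy)-4,6-bis{[2,4-bis(benzyloxy)-3-butanoyl-6-methoxy-5-methylphenyl]methyl}-2-(trimethylsilyl)phenyl trifluoromethanesulfonate, via aryllithium 12 (not isolated), via lithium phenoxide 13 (not isolated), via enol-ether triflate 14 (not isolated)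
Conditions: n-BuLi (1.1 equiv), THF, −78 °C; Tf2O (1.1 equiv), −78 °C; then 0.5 M HCl, THF, 0 °C
Reagents that add atoms: trifluoromethanesulfonic anhydride, O=S(=O)(OS(=O)(=O)C(F)(F)F)C(F)(F)F
Why: Bromine–lithium exchange gives an aryllithium whose neighbouring O-silyl group migrates to carbon (1,3 retro-Brook rearrangement), the resulting phenoxide is triflated much faster than the neutral silyl enol ethers, and dilute acid then hydrolyses the enol ethers back to ketones without cleaving the aryl–silicon bond of the triflate-deactivated ring.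

Step 10
Reactants: 15 the 2-(trimethylsilyl)aryl triflate; 16 butyric acid
Product: 19 1-[2,4-bis(benzyloxy)-3,5-bis{[2,4-bis(benzyloxy)-3-butanoyl-6-methoxy-5-methylphenyl]methyl}-6-hydroxyphenyl]butan-1-one, via aryne 17 (not isolated), via aryl caesium ester 18 (not isolated)
Conditions: butyric acid (1.5 equiv), CsF (4 equiv), THF, 125 °C, sealed tube
Reagents that add atoms: none
Why: Fluoride attacks silicon and triflate leaves (1,2-elimination) to give aryne 17; butanoate adds through oxygen to C2, the aryne carbon remote from the C6 benzyloxy group, so the charge develops at C1 beside that inductively withdrawing oxygen, and aryl anion 18 attacks its own ester carbonyl, the four-membered alkoxide opening to the ortho-acyl phenoxide, which is protonated. The closest known reaction type is the fluoride-mediated insertion of arynes from ortho-silylaryl triflates into the C–O bond of carboxylic acids to give ortho-hydroxyaryl ketones. No ring is closed and no stereocentre is formed. The step needs regioselective addition to an unsymmetrical aryne, which the C6 benzyloxy group flanking the triple bond should secure, the C3 neighbour being only an alkyl group. It also needs acyl transfer to outrun protonation of 18, which heating in THF and a small excess of acid should favour. Benzyl ethers, methyl ethers and the hindered outer ketones are spectators under CsF.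

Step 11
Reactants: 19 hexa-O-benzyl ketone
Product: 20 1-[3,5-bis[(3-butanoyl-2,4-dihydroxy-6-methoxy-5-methylphenyl)methyl]-2,4,6-trihydroxyphenyl]butan-1-one (target)
Conditions: H2 (1 atm), 10% Pd/C, EtOAc/MeOH, rt
Reagents that add atoms: none
Why: Heterogeneous hydrogenolysis of six aryl benzyl ethers, under which the hindered, hydrogen-bonded aryl ketones and the diarylmethane bridges should not be reduced at one atmosphere and room temperature.

**Compound list**

1 | 2-methylphloroglucinol | Cc1c(O)cc(O)cc1O | starting material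
2 | butyryl chloride | CCCC(=O)Cl | starting material
3 | 1-(2,4,6-trihydroxy-3-methylphenyl)butan-1-one | CCCC(=O)c1c(O)c(C)c(O)cc1O | intermediate
4 | aspidinol, 1-(2,6-dihydroxy-4-methoxy-3-methylphenyl)butan-1-one | CCCC(=O)c1c(O)c(C)c(OC)cc1O | intermediate
5 | 3-butanoyl-2,4-dihydroxy-6-methoxy-5-methylbenzaldehyde | CCCC(=O)c1c(O)c(C)c(OC)c(C=O)c1O | intermediate
6 | 2,4-bis(benzyloxy)-3-butanoyl-6-methoxy-5-methylbenzaldehyde | CCCC(=O)c1c(OCc2ccccc2)c(C)c(OC)c(C=O)c1OCc1ccccc1 | intermediate
7 | 1-[2,6-bis(benzyloxy)-3-(hydroxymethyl)-4-methoxy-5-methylphenyl]butan-1-one | CCCC(=O)c1c(OCc2ccccc2)c(C)c(OC)c(CO)c1OCc1ccccc1 | intermediate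
8 | 3,5-bis(benzyloxy)phenol | Oc1cc(OCc2ccccc2)cc(OCc2ccccc2)c1 | starting material
9 | 3,5-bis(benzyloxy)-2-bromophenol | Oc1cc(OCc2ccccc2)cc(OCc2ccccc2)c1Br | intermediate
10 | 3,5-bis(benzyloxy)-4,6-bis{[2,4-bis(benzyloxy)-3-butanoyl-6-methoxy-5-methylphenyl]methyl}-2-bromophenol | Brc1c(O)c(Cc2c(OCc3ccccc3)c(C(=O)CCC)c(OCc3ccccc3)c(C)c2OC)c(OCc2ccccc2)c(Cc2c(OCc3ccccc3)c(C(=O)CCC)c(OCc3ccccc3)c(C)c2OC)c1OCc1ccccc1 | intermediate
11 | tris-silyl derivative of 10 (aryl O-SiMe3; both ketones as (Z)-trimethylsilyl enol ethers) | Brc1c(O[Si](C)(C)C)c(Cc2c(OCc3ccccc3)c(/C(O[Si](C)(C)C)=C/CC)c(OCc3ccccc3)c(C)c2OC)c(OCc2ccccc2)c(Cc2c(OCc3ccccc3)c(/C(O[Si](C)(C)C)=C/CC)c(OCc3ccccc3)c(C)c2OC)c1OCc1ccccc1 | intermediate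
12 | aryllithium from 11 (lithium at C1, O-SiMe3 at C2) | [Li]c1c(O[Si](C)(C)C)c(Cc2c(OCc3ccccc3)c(/C(O[Si](C)(C)C)=C/CC)c(OCc3ccccc3)c(C)c2OC)c(OCc2ccccc2)c(Cc2c(OCc3ccccc3)c(/C(O[Si](C)(C)C)=C/CC)c(OCc3ccccc3)c(C)c2OC)c1OCc1ccccc1 | intermediate (not isolated)
13 | lithium 2-(trimethylsilyl)phenoxide after silyl migration (enol ethers intact) | C[Si](C)(C)c1c(O[Li])c(Cc2c(OCc3ccccc3)c(/C(O[Si](C)(C)C)=C/CC)c(OCc3ccccc3)c(C)c2OC)c(OCc2ccccc2)c(Cc2c(OCc3ccccc3)c(/C(O[Si](C)(C)C)=C/CC)c(OCc3ccccc3)c(C)c2OC)c1OCc1ccccc1 | intermediate (not isolated)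
14 | 2-(trimethylsilyl)aryl triflate with both ketones still as (Z)-silyl enol ethers | C[Si](C)(C)c1c(OS(=O)(=O)C(F)(F)F)c(Cc2c(OCc3ccccc3)c(/C(O[Si](C)(C)C)=C/CC)c(OCc3ccccc3)c(C)c2OC)c(OCc2ccccc2)c(Cc2c(OCc3ccccc3)c(/C(O[Si](C)(C)C)=C/CC)c(OCc3ccccc3)c(C)c2OC)c1OCc1ccccc1 | intermediate (not isolated)
15 | 3,5-bis(benzyloxy)-4,6-bis{[2,4-bis(benzyloxy)-3-butanoyl-6-methoxy-5-methylphenyl]methyl}-2-(trimethylsilyl)phenyl trifluoromethanesulfonate | C[Si](C)(C)c1c(OS(=O)(=O)C(F)(F)F)c(Cc2c(OCc3ccccc3)c(C(=O)CCC)c(OCc3ccccc3)c(C)c2OC)c(OCc2ccccc2)c(Cc2c(OCc3ccccc3)c(C(=O)CCC)c(OCc3ccccc3)c(C)c2OC)c1OCc1ccccc1 | intermediate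
16 | butyric acid | CCCC(=O)O | starting material
17 | aryne: 3,5-bis(benzyloxy)-4,6-bis(arylmethyl)benzyne, triple bond between the former C–Si and C–OTf carbons | C1#CC(Cc2c(OCc3ccccc3)c(C(=O)CCC)c(OCc3ccccc3)c(C)c2OC)=C(OCc2ccccc2)C(Cc2c(OCc3ccccc3)c(C(=O)CCC)c(OCc3ccccc3)c(C)c2OC)=C1OCc1ccccc1 | intermediate (not isolated)
18 | aryl caesium bearing the ortho butanoate ester (metal at C1, ester oxygen at C2) | [Cs]c1c(OC(=O)CCC)c(Cc2c(OCc3ccccc3)c(C(=O)CCC)c(OCc3ccccc3)c(C)c2OC)c(OCc2ccccc2)c(Cc2c(OCc3ccccc3)c(C(=O)CCC)c(OCc3ccccc3)c(C)c2OC)c1OCc1ccccc1 | intermediate (not isolated)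
19 | 1-[2,4-bis(benzyloxy)-3,5-bis{[2,4-bis(benzyloxy)-3-butanoyl-6-methoxy-5-methylphenyl]methyl}-6-hydroxyphenyl]butan-1-one | CCCC(=O)c1c(O)c(Cc2c(OCc3ccccc3)c(C(=O)CCC)c(OCc3ccccc3)c(C)c2OC)c(OCc2ccccc2)c(Cc2c(OCc3ccccc3)c(C(=O)CCC)c(OCc3ccccc3)c(C)c2OC)c1OCc1ccccc1 | intermediate
20 | 1-[3,5-bis[(3-butanoyl-2,4-dihydroxy-6-methoxy-5-methylphenyl)methyl]-2,4,6-trihydroxyphenyl]butan-1-one | CCCC(=O)c1c(O)c(Cc2c(O)c(C(=O)CCC)c(O)c(C)c2OC)c(O)c(Cc2c(O)c(C(=O)CCC)c(O)c(C)c2OC)c1O | target

**Totals.** Total step count: 11. Longest linear sequence: 10 steps (steps 1–5, then 7–11).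

**Steps most likely to fail**

1. Step 10 (key step). The aryl anion may be protonated before the acyl group migrates, which would give the aryl ester and no ketone. The fully substituted aryne may also be captured intramolecularly by an ether oxygen of a neighbouring arm, or add butanoate with eroded regioselectivity. Fallback without an aryne, setting out from aspidinol 4 and returning at target 20: aminomethylation of 4 with dimethylmethyleneiminium iodide should give the Mannich base 1-{3-[(dimethylamino)methyl]-2,6-dihydroxy-4-methoxy-5-methylphenyl}butan-1-one F1. Heating two equivalents of it in dioxane with 1-(2,4,6-trihydroxyphenyl)butan-1-one F2 (from phloroglucinol and 2 with AlCl3) should release the ortho-quinone methide of the aspidinol unit. This alkylates both free ring carbons of the central ketone and gives 20 directly, so no protecting groups are needed.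

2. Step 9. Butyllithium may attack silicon or an incompletely masked carbonyl, the aryllithium may be protonated before the silyl shift, or the enol-ether hydrolysis may cost the aryl–silicon bond. Fallback without an organolithium, setting out from 10 and returning at 15: palladium-catalysed silylation of the aryl bromide with hexamethyldisilane (Pd2(dba)3, a bulky biaryl di-tert-butylphosphine, LiOAc, DMF, 100 °C) tolerates ketones. After mild cleavage of any O-silyl group it should give 3,5-bis(benzyloxy)-4,6-bis{[2,4-bis(benzyloxy)-3-butanoyl-6-methoxy-5-methylphenyl]methyl}-2-(trimethylsilyl)phenol F3. Triflation of this phenol with Tf2O and pyridine in CH2Cl2 at 0 °C then gives 15.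

3. Step 7. The acid may reverse and exchange the newly formed methylene bridges, the benzylic alcohol may homo-couple with loss of formaldehyde, or the second benzylation at the position between two benzyloxy groups may stall. Fallback by cross-coupling in place of cationic alkylation, setting out from 9 and 7 and returning at 10: iodination of 9 with N-iodosuccinimide at its two free ring carbons should give 3,5-bis(benzyloxy)-2-bromo-4,6-diiodophenol F4. Alcohol 7 is converted with MsCl, Et3N and LiCl into 1-[2,6-bis(benzyloxy)-3-(chloromethyl)-4-methoxy-5-methylphenyl]butan-1-one F5. Zinc dust with LiCl in THF inserts to give the ketone-tolerant benzylic zinc chloride F6. A twofold Negishi coupling of the zinc reagent with the diiodide (Pd(OAc)2, SPhos, THF, rt) at the two carbon–iodine bonds, which react before the carbon–bromine bond, should give 10.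

**Further compounds**

F1 | step 10 | 1-{3-[(dimethylamino)methyl]-2,6-dihydroxy-4-methoxy-5-methylphenyl}butan-1-one | CCCC(=O)c1c(O)c(C)c(OC)c(CN(C)C)c1O
F2 | step 10 | 1-(2,4,6-trihydroxyphenyl)butan-1-one | CCCC(=O)c1c(O)cc(O)cc1O
F3 | step 9 | 3,5-bis(benzyloxy)-4,6-bis{[2,4-bis(benzyloxy)-3-butanoyl-6-methoxy-5-methylphenyl]methyl}-2-(trimethylsilyl)phenol | C[Si](C)(C)c1c(O)c(Cc2c(OCc3ccccc3)c(C(=O)CCC)c(OCc3ccccc3)c(C)c2OC)c(OCc2ccccc2)c(Cc2c(OCc3ccccc3)c(C(=O)CCC)c(OCc3ccccc3)c(C)c2OC)c1OCc1ccccc1
F4 | step 7 | 3,5-bis(benzyloxy)-2-bromo-4,6-diiodophenol | Oc1c(Br)c(OCc2ccccc2)c(I)c(OCc2ccccc2)c1I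
F5 | step 7 | 1-[2,6-bis(benzyloxy)-3-(chloromethyl)-4-methoxy-5-methylphenyl]butan-1-one | CCCC(=O)c1c(OCc2ccccc2)c(C)c(OC)c(CCl)c1OCc1ccccc1
F6 | step 7 | {[2,4-bis(benzyloxy)-3-butanoyl-6-methoxy-5-methylphenyl]methyl}zinc chloride | CCCC(=O)c1c(OCc2ccccc2)c(C)c(OC)c(C[Zn]Cl)c1OCc1ccccc1
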